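**Assumption:** iridoid numbering is used for atom labels (C1 acetal carbon, O2, C3=C4, C5/C9 ring fusion, C6, C7 bearing OAc, C8 bearing OH and C10H2OH, C11 = CH2O on C4). In this numbering the target is (1S,5S,7S,8R,9S), with H-5, H-9, 7-OAc, C10 and the 1-O-acyl group on one face and 8-OH on the other.

## Retrosynthetic overview

1. Target ⇐ C10 desilylation ⇐ C1 O-isovalerylation of a lactol ⇐ partial reduction of a cis-fused enol δ-lactone that already carries 7-OAc, 8-OH and 11-O-isovalerate.
2. Enol lactone ⇐ convergent Pd-catalysed, carboxylate-directed β-C(sp3)–H alkenylation/lactonisation (formal [3+3]): forms C4–C5, then O2–C3, joining a cyclopentane acid (C1, C5–C10) to a (Z)-β-alkoxy vinyl iodide (C3, C4, C11).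
3. Acid ⇐ alcohol oxidation ⇐ acetate opening of a hydroxyl-directed epoxide (C7, C8) ⇐ Still–Wittig [2,3] shift (C9–C1) ⇐ CBS reduction of 2-(silyloxymethyl)cyclopentenone.
4. Vinyl iodide ⇐ isovalerylation, ester reduction and α-iodination of a β-(trifluoroethoxy)acrylate ⇐ methyl propiolate.
5. Ring order: the cyclopentane comes from the first starting material; the dihydropyran is closed last, in the key step.

## Fragment A (cyclopentane acid)

**Step 1**
Reactants: 1, 2-(hydroxymethyl)cyclopent-2-en-1-one
Product: 2, 2-{[(tert-butyldimethylsilyl)oxy]methyl}cyclopent-2-en-1-one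
Conditions: TBSCl, imidazole, CH2Cl2, 0 °C to rt
Reagents that add atoms: tert-butyldimethylsilyl chloride, CC(C)(C)[Si](C)(C)Cl
Why: Standard imidazole-promoted silylation of a primary alcohol; the enone is untouched.

**Step 2**
Reactants: 2, 2-{[(TBS)oxy]methyl}cyclopent-2-en-1-one
Product: 3, (R)-2-{[(TBS)oxy]methyl}cyclopent-2-en-1-ol
Conditions: (S)-Me-CBS (15 mol %), BH3·SMe2, THF, −20 °C
Reagents that add atoms: none
Why: Corey–Bakshi–Shibata 1,2-reduction with the α-substituted alkenyl arm as the large group gives the (R)-allylic alcohol, the stereocentre that is relayed to C9 in step 4.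

**Step 3**
Reactants: 3, (R)-allylic alcohol
Product: 4, tributyl{[((R)-2-{[(TBS)oxy]methyl}cyclopent-2-en-1-yl)oxy]methyl}stannane
Conditions: KH, Bu3SnCH2I, THF, 0 °C to rt
Reagents that add atoms: (iodomethyl)tributylstannane, CCCC[Sn](CCCC)(CCCC)CI
Why: Williamson etherification of the potassium alkoxide gives the Still stannylmethyl ether without touching the stereocentre.

**Step 4**
Reactants: 4, stannylmethyl ether
Product: 5, (S)-(2-{[(TBS)oxy]methyl}cyclopent-2-en-1-yl)methanol
Conditions: n-BuLi, THF, −78 °C
Reagents that add atoms: none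
Why: Sn–Li exchange then Still–Wittig [2,3]-sigmatropic rearrangement, which is suprafacial, so the C–O chirality is transferred to the new C9–C1 bond (C9 = S) and the alkene moves to C7=C8.

**Step 5**
Reactants: 5, (S)-homoallylic alcohol
Product: 6, [(1R,2R,5R)-1-{[(TBS)oxy]methyl}-6-oxabicyclo[3.1.0]hexan-2-yl]methanol (epoxide cis to CH2OH)
Conditions: VO(acac)2 (5 mol %), t-BuOOH, CH2Cl2, 0 °C to rt
Reagents that add atoms: tert-butyl hydroperoxide, CC(C)(C)OO
Why: Hydroxyl-directed vanadium epoxidation delivers oxygen to the alkene face syn to the CH2OH group, fixing the C8–O bond cis to C1.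

**Step 6**
Reactants: 6, cis-epoxy alcohol
Product: 7, (1S,2R,3R)-2-hydroxy-3-(hydroxymethyl)-2-{[(TBS)oxy]methyl}cyclopentyl acetate
Conditions: CsOAc, AcOH (1 equiv), DMF, 80 °C
Reagents that add atoms: caesium acetate, CC(=O)[O-].[Cs+]
Why: SN2 epoxide opening by acetate at the secondary carbon C7 (C8 is fully substituted) with inversion gives the trans 7-OAc/8-OH array with C10 cis to the acetate (C7 = S, C8 = R).

**Step 7**
Reactants: 7, acetoxy diol
Product: 8, (1S,2R,3S)-3-acetoxy-2-hydroxy-2-{[(TBS)oxy]methyl}cyclopentane-1-carboxylic acid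
Conditions: TEMPO (cat.), PhI(OAc)2, MeCN/pH 7 buffer, rt
Reagents that add atoms: water (O), O
Why: TEMPO/PhI(OAc)2 oxidation takes the primary alcohol to the acid; the tertiary alcohol, acetate and silyl ether are inert and C9 is not epimerised under neutral conditions.

## Fragment B (vinyl iodide)

**Step 8**
Reactants: 9, methyl propiolate
Product: 10, methyl (E)-3-(2,2,2-trifluoroethoxy)acrylate
Conditions: CF3CH2OH, DABCO (10 mol %), CH2Cl2, 0 °C to rt
Reagents that add atoms: 2,2,2-trifluoroethanol, OCC(F)(F)F
Why: Amine-catalysed oxa-Michael addition to the propiolate gives the (E)-β-alkoxyacrylate; the electron-poor trifluoroethyl enol ether is chosen to be less ionisable and a better leaving group later.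

**Step 9**
Reactants: 10, methyl (E)-3-(2,2,2-trifluoroethoxy)acrylate
Product: 11, methyl (Z)-2-iodo-3-(2,2,2-trifluoroethoxy)acrylate
Conditions: NIS, AcOH, CH2Cl2, rt; then Et3N
Reagents that add atoms: N-iodosuccinimide, O=C1CCC(=O)N1I
Why: Electrophilic iodination at the enol-ether β-carbon followed by base-induced elimination (addition–elimination) gives the α-iodo acrylate with iodine cis to the alkoxy group.

**Step 10**
Reactants: 11, methyl (Z)-2-iodo-3-(2,2,2-trifluoroethoxy)acrylate
Product: 12, (Z)-2-iodo-3-(2,2,2-trifluoroethoxy)prop-2-en-1-ol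
Conditions: DIBAL-H (2.2 equiv), CH2Cl2, −78 °C
Reagents that add atoms: none
Why: DIBAL 1,2-reduction of the vinylogous carbonate ester gives the allylic alcohol (future C11) with the vinyl iodide and alkene geometry intact.

**Step 11**
Reactants: 12, (Z)-2-iodo-3-(2,2,2-trifluoroethoxy)prop-2-en-1-ol
Product: 13, (Z)-2-iodo-3-(2,2,2-trifluoroethoxy)allyl 3-methylbutanoate
Conditions: isovaleryl chloride, pyridine, CH2Cl2, 0 °C
Reagents that add atoms: 3-methylbutanoyl chloride, CC(C)CC(=O)Cl
Why: Simple acylation of the primary alcohol under basic, non-ionising conditions installs the C11 isovalerate before coupling.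

## Coupling and endgame

**Step 12 (key step)**
Reactants: 8, (1S,2R,3S)-3-acetoxy-2-hydroxy-2-{[(TBS)oxy]methyl}cyclopentane-1-carboxylic acid; 13, (Z)-2-iodo-3-(2,2,2-trifluoroethoxy)allyl 3-methylbutanoate
Product: 14, (4aS,6S,7R,7aS)-6-acetoxy-7-hydroxy-7-{[(TBS)oxy]methyl}-4-[(3-methylbutanoyloxy)methyl]-4a,5,6,7,7a-pentahydrocyclopenta[c]pyran-1-one (cis-fused enol δ-lactone)
Conditions: Pd(OAc)2 (10 mol %), Ac-Gly-OH (20 mol %), Ag2CO3, K2HPO4, 4 Å MS, t-AmylOH, 80 °C
Reagents that add atoms: none
Why: Proposed new method: the κ-carboxylate directs concerted metalation–deprotonation of the only β-C–H available (C5–H cis to CO2H; C8 has no hydrogen) to give a five-membered palladacycle; oxidative addition of vinyl iodide 13 gives Pd(IV), and C(sp3)–C(sp2) reductive elimination with retention sets C5 cis to C9 and keeps C5 cis to the OCH2CF3 group; the Pd(II)-bound carboxylate then adds 6-endo to the enol ether and β-trifluoroethoxide is eliminated (intramolecular trans-vinylation) to close the lactone, with AgI precipitation driving turnover. The closest known reactions are 8-aminoquinoline-directed Pd(II)/Pd(IV) cis-β-C–H alkenylation of cycloalkanecarboxamides with vinyl iodides, free-acid-directed β-C(sp3)–H arylation and olefination–lactonisation, and Pd(II)-catalysed vinyl exchange between vinyl ethers and carboxylic acids.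

**Step 13**
Reactants: 14, enol δ-lactone
Product: 15, (1R,4aS,6S,7R,7aS)-6-acetoxy-1,7-dihydroxy-7-{[(TBS)oxy]methyl}-4-[(3-methylbutanoyloxy)methyl]-1,4a,5,6,7,7a-hexahydrocyclopenta[c]pyran (lactol, 1β-OH major anomer)
Conditions: DIBAL-H (2.1 equiv), CH2Cl2, −78 °C; Rochelle salt work-up; used at once
Reagents that add atoms: none
Why: Half-reduction of the activated enol lactone (the nepetalactone-to-nepetalactol type) is faster than attack on the alkyl acetate and isovalerate, and the tetrahedral aluminate is stable at −78 °C; one equivalent is consumed by the tertiary OH.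

**Step 14**
Reactants: 15, lactol
Product: 16, 10-O-TBS derivative of the target, (1S,4aS,6S,7R,7aS)-configured 1-O-isovalerate
Conditions: isovaleryl chloride, pyridine, DMAP (cat.), CH2Cl2, −20 to 0 °C
Reagents that add atoms: 3-methylbutanoyl chloride, CC(C)CC(=O)Cl
Why: The equilibrating lactol is acylated as its 1β anomer (oxygen cis to H-9, pseudo-axial and anomerically stabilised, on the convex face), as is usual for iridoid aglycone lactols, and the hindered tertiary 8-OH does not react.

**Step 15**
Reactants: 16, 10-O-TBS derivative of the target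
Product: 17, target
Conditions: HF·pyridine, pyridine, THF, 0 °C
Reagents that add atoms: none
Why: Buffered fluoride desilylation of the primary TBS ether leaves the acyl acetal, enol ether and three esters intact, and the trans 7-OAc/8-OH relationship prevents acetyl migration.

## Compound list

1 | 2-(hydroxymethyl)cyclopent-2-en-1-one | O=C1CCC=C1CO | starting material
2 | 2-{[(tert-butyldimethylsilyl)oxy]methyl}cyclopent-2-en-1-one | O=C1CCC=C1CO[Si](C)(C)C(C)(C)C | intermediate
3 | (R)-2-{[(TBS)oxy]methyl}cyclopent-2-en-1-ol | O[C@@H]1CCC=C1CO[Si](C)(C)C(C)(C)C | intermediate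
4 | tributyl{[((R)-2-{[(TBS)oxy]methyl}cyclopent-2-en-1-yl)oxy]methyl}stannane | CCCC[Sn](CCCC)(CCCC)CO[C@@H]1CCC=C1CO[Si](C)(C)C(C)(C)C | intermediate
5 | (S)-(2-{[(TBS)oxy]methyl}cyclopent-2-en-1-yl)methanol | OC[C@H]1CCC=C1CO[Si](C)(C)C(C)(C)C | intermediate
6 | [(1R,2R,5R)-1-{[(TBS)oxy]methyl}-6-oxabicyclo[3.1.0]hexan-2-yl]methanol | OC[C@H]1CC[C@H]2O[C@@]12CO[Si](C)(C)C(C)(C)C | intermediate
7 | (1S,2R,3R)-2-hydroxy-3-(hydroxymethyl)-2-{[(TBS)oxy]methyl}cyclopentyl acetate | OC[C@H]1CC[C@H](OC(C)=O)[C@]1(O)CO[Si](C)(C)C(C)(C)C | intermediate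
8 | (1S,2R,3S)-3-acetoxy-2-hydroxy-2-{[(TBS)oxy]methyl}cyclopentane-1-carboxylic acid | OC(=O)[C@H]1CC[C@H](OC(C)=O)[C@]1(O)CO[Si](C)(C)C(C)(C)C | intermediate
9 | methyl propiolate | C#CC(=O)OC | starting material
10 | methyl (E)-3-(2,2,2-trifluoroethoxy)acrylate | FC(F)(F)CO/C=C/C(=O)OC | intermediate
11 | methyl (Z)-2-iodo-3-(2,2,2-trifluoroethoxy)acrylate | FC(F)(F)CO/C=C(\I)C(=O)OC | intermediate
12 | (Z)-2-iodo-3-(2,2,2-trifluoroethoxy)prop-2-en-1-ol | FC(F)(F)CO/C=C(\I)CO | intermediate
13 | (Z)-2-iodo-3-(2,2,2-trifluoroethoxy)allyl 3-methylbutanoate | FC(F)(F)CO/C=C(\I)COC(=O)CC(C)C | intermediate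
14 | (4aS,6S,7R,7aS) cis-fused enol δ-lactone (C1=O, 7-OAc, 8-OH, 10-OTBS, 11-O-isovalerate) | CC(=O)O[C@H]1C[C@@H]2C(COC(=O)CC(C)C)=COC(=O)[C@@H]2[C@@]1(O)CO[Si](C)(C)C(C)(C)C | intermediate
15 | (1R,4aS,6S,7R,7aS) lactol (1β-OH) | CC(=O)O[C@H]1C[C@@H]2C(COC(=O)CC(C)C)=CO[C@@H](O)[C@@H]2[C@@]1(O)CO[Si](C)(C)C(C)(C)C | intermediate
16 | 10-O-TBS derivative of the target | CC(=O)O[C@H]1C[C@@H]2C(COC(=O)CC(C)C)=CO[C@@H](OC(=O)CC(C)C)[C@@H]2[C@@]1(O)CO[Si](C)(C)C(C)(C)C | intermediate
17 | target | CC(=O)O[C@H]1C[C@@H]2C(COC(=O)CC(C)C)=CO[C@@H](OC(=O)CC(C)C)[C@@H]2[C@@]1(O)CO | target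

## Step count

Total steps: 15 (fragment A, 7; fragment B, 4; coupling and endgame, 4).
Longest linear sequence: 11 (steps 1–7, then 12–15).

## Steps most likely to fail, with fallbacks

1. **Step 12 (proposed new annulation).** Risks: a secondary C–H bond on a free acid bearing an α-hydrogen is a demanding substrate; the vinylogous-acylal iodide 13 may ionise under Ag(I); the 8-OH may add to the enol ether instead of the carboxylate.
   Fallback (known chemistry): make the 8-aminoquinoline amide of the acid and run the established Pd(OAc)2/AgOAc auxiliary-directed cis-β-C–H alkenylation with the robust methyl (Z)-2-iodo-3-methoxyacrylate. Then remove the auxiliary (N-Boc activation, LiOOH) and close the lactone by acid-catalysed addition–elimination on the β-methoxyacrylate. In this variant C7 is carried as a silyl ether, and C11 is reduced together with the lactone and acylated at the end.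

2. **Step 6 (regioselective acetate opening of the trisubstituted epoxide).** Risks: slow SN2 next to the quaternary carbon, or competing attack at C8.
   Fallback: reverse the epoxide logic. Protect the primary alcohol of 5 as a TBDPS ether and epoxidise with mCPBA on the face anti to the C9 substituent. Open that epoxide with dilute aqueous acid at the tertiary carbon (SN1-like, inversion at C8) to reach the same trans-diol, then acetylate the secondary 7-OH selectively.

3. **Steps 13–14 (chemoselective lactone reduction; labile lactol with a β-acyloxy leaving group; C1 configuration).** Risks: ester cleavage, ring-opening and elimination of the C11 isovalerate, or a poor anomer ratio.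
   Fallback: carry C11 as a TBS ether (silylate 12 instead of acylating it), so the lactol has no leaving group. Reduce, isovalerylate C1 under equilibrating conditions, remove both silyl groups with HF·pyridine, and acylate the unhindered allylic C11–OH selectively over the neopentyl C10–OH (1 equiv isovaleryl chloride/collidine at −40 °C, or lipase with vinyl isovalerate).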